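**Assumption:** the lipase in step 4 acylates the (S)-alcohol of the racemate faster; if it prefers the (R)-alcohol, the recovered (S)-alcohol is propanoylated instead and nothing downstream changes.

## Retrosynthetic overview

1. Target 19 ← tris-angeloylation of triol enone 17 (one molecule of angelic anhydride per hydroxyl) ← two hydroxyl-directed reductions and ketal hydrolysis of tricyclic β-diketone 15.
2. 15 ← one-flask enolate cascade on bromo keto-lactone 13: transannular lactone-enolate alkylation closes the cyclobutane, then O→C acyl transfer (Claisen) closes the seven-membered carbocycle.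
3. 13 ← cis-fused seven-membered lactone 10 ← intramolecular Michael addition of a tethered propanoate onto quinone monoketal 9.
4. 9 ← oxidative dearomatization of phenol 8; the quaternary carbon comes from an aromatic Claisen rearrangement (1 + 2) and is resolved by a lipase that also installs the tether.
5. Ring order: arene → cyclohexadienone → temporary lactone → cyclobutane and cycloheptanedione together → enone unveiled last.

## Route

Step 1
Reactants: 1 4-methoxy-2-methylphenol; 2 methyl (2E)-4-bromo-2-methylbut-2-enoate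
Product: 3 methyl (2E)-4-(4-methoxy-2-methylphenoxy)-2-methylbut-2-enoate
Conditions: K2CO3, acetone, reflux
Reagents that add atoms: none
Why: Williamson etherification, SN2 of the phenoxide at the primary allylic bromide.

Step 2
Reactants: 3 methyl (2E)-4-(4-methoxy-2-methylphenoxy)-2-methylbut-2-enoate
Product: 5 rac-3-ethenyl-5-methoxy-3,7-dimethyl-1-benzofuran-2(3H)-one, via hydroxy ester 4 (not isolated)
Conditions: PhNEt2, 190 °C
Reagents that add atoms: none
Why: Aromatic Claisen rearrangement ([3,3]) onto the only free ortho position creates the quaternary carbon (methyl, vinyl, ester, aryl) as a racemate, and the phenol then lactonizes onto the ester.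

Step 3
Reactants: 5 rac-3-ethenyl-5-methoxy-3,7-dimethyl-1-benzofuran-2(3H)-one
Product: 6 rac-2-(1-hydroxy-2-methylbut-3-en-2-yl)-4-methoxy-6-methylphenol
Conditions: LiAlH4, THF, 0 °C to rt
Reagents that add atoms: none
Why: Hydride reduction of the aryl lactone frees the phenol and gives the neopentyl primary alcohol.

Step 4
Reactants: 6 rac-2-(1-hydroxy-2-methylbut-3-en-2-yl)-4-methoxy-6-methylphenol; 7 ethenyl propanoate
Product: 8 (2S)-2-(2-hydroxy-5-methoxy-3-methylphenyl)-2-methylbut-3-en-1-yl propanoate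
Conditions: Burkholderia cepacia lipase (Amano PS), t-BuOMe, 30 °C, stopped near 45% conversion
Reagents that add atoms: none
Why: Lipase-catalysed kinetic resolution (irreversible transesterification) acylates only the primary hydroxyl of one enantiomer, which fixes the (S) quaternary centre and installs the propanoate tether at once; the (R)-alcohol stays unreacted and is separated.

Step 5
Reactants: 8 (2S)-2-(2-hydroxy-5-methoxy-3-methylphenyl)-2-methylbut-3-en-1-yl propanoate
Product: 9 (2S)-2-(3,3-dimethoxy-5-methyl-6-oxocyclohexa-1,4-dien-1-yl)-2-methylbut-3-en-1-yl propanoate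
Conditions: PhI(OAc)2, MeOH, 0 °C
Reagents that add atoms: methanol, CO
Why: Oxidative dearomatization of the para-methoxyphenol gives the quinone monoketal, which masks the future enone carbonyl and exposes a cross-conjugated dienone.

Step 6
Reactants: 9 (2S)-2-(3,3-dimethoxy-5-methyl-6-oxocyclohexa-1,4-dien-1-yl)-2-methylbut-3-en-1-yl propanoate
Product: 10 (1S,5aR,9aS)-1-ethenyl-6,6-dimethoxy-1,5,8-trimethyl-1,2,5,5a,6,9a-hexahydro-3-benzoxepine-4,9-dione (both epimers at the lactone α-carbon)
Conditions: LiN(SiMe3)2, THF, −78 to 0 °C; AcOH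
Reagents that add atoms: none
Why: Intramolecular Michael addition (7-exo-trig) of the propanoate enolate to the only β-carbon the tether can reach, where any 1,2-adduct reverts on warming, the tether closes from the dienone face that leaves the smaller methyl of the quaternary carbon beside the new bond, and kinetic protonation opposite the new lactone ring gives the cis ring fusion.

Step 7
Reactants: 10 (1S,5aR,9aS)-1-ethenyl-6,6-dimethoxy-1,5,8-trimethyl-1,2,5,5a,6,9a-hexahydro-3-benzoxepine-4,9-dione
Product: 11 (1S,5aR,9R,9aS)-1-ethenyl-9-hydroxy-6,6-dimethoxy-1,5,8-trimethyl-1,5,5a,6,9,9a-hexahydro-3-benzoxepin-4(2H)-one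
Conditions: NaBH4, CeCl3·7H2O, MeOH, −78 °C
Reagents that add atoms: none
Why: Luche 1,2-reduction of the enone leaves the lactone alone, and hydride enters opposite the axial lactone arm, so the hydroxyl ends on the same face as the lactone bridge.

Step 8
Reactants: 11 (1S,5aR,9R,9aS)-1-ethenyl-9-hydroxy-6,6-dimethoxy-1,5,8-trimethyl-1,5,5a,6,9,9a-hexahydro-3-benzoxepin-4(2H)-one
Product: 12 (1S,5aR,9R,9aS)-1-acetyl-9-hydroxy-6,6-dimethoxy-1,5,8-trimethyl-1,5,5a,6,9,9a-hexahydro-3-benzoxepin-4(2H)-one
Conditions: PdCl2 (10 mol %), Cu(OAc)2·H2O (20 mol %), O2 (1 atm), DMA–H2O 7:1, rt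
Reagents that add atoms: water, O
Why: Wacker oxidation with Markovnikov selectivity turns the vinyl group on the quaternary carbon into the methyl ketone, and the acetate-buffered copper co-catalyst spares the allylic ketal.

Step 9
Reactants: 12 (1S,5aR,9R,9aS)-1-acetyl-9-hydroxy-6,6-dimethoxy-1,5,8-trimethyl-1,5,5a,6,9,9a-hexahydro-3-benzoxepin-4(2H)-one
Product: 13 (1S,5aS,9S,9aS)-1-acetyl-9-bromo-6,6-dimethoxy-1,5,8-trimethyl-1,5,5a,6,9,9a-hexahydro-3-benzoxepin-4(2H)-one
Conditions: PPh3, CBr4, 2,6-lutidine, CH2Cl2, 0 °C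
Reagents that add atoms: tetrabromomethane, BrC(Br)(Br)Br
Why: Appel bromination inverts the allylic carbinol (SN2), which places bromide on the face opposite the lactone bridge as the ring closure needs.

Step 10
Reactants: 13 (1S,5aS,9S,9aS)-1-acetyl-9-bromo-6,6-dimethoxy-1,5,8-trimethyl-1,5,5a,6,9,9a-hexahydro-3-benzoxepin-4(2H)-one
Product: 15 (1R,2R,6S,7S,8R)-6-(hydroxymethyl)-11,11-dimethoxy-2,6,9-trimethyltricyclo[5.4.0.0(2,8)]undec-9-ene-3,5-dione, via tricyclic keto-lactone 14 (not isolated)
Conditions: LiN(iPr)2 (3.2 equiv), THF, −78 °C (inverse addition) to rt; aq NH4Cl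
Reagents that add atoms: none
Why: Proposed new method: excess amide base makes the ketone enolate and the lactone enolate together, which enforces the order of events because the deprotonated lactone carbonyl cannot be acylated, so the lactone enolate first displaces the allylic bromide across the ring (4-exo-tet, inversion, the quaternary cyclobutane carbon held in the right orientation by the lactone ring, bromide epimers equilibrating through LiBr) to give 14, and only then does the methyl ketone enolate add to the now non-enolizable lactone carbonyl and expel the alkoxide (Claisen ring switch, driven by β-diketonate formation) to close the seven-membered carbocycle and free the hydroxymethyl group; the closest known reactions are the keto-tosylate cyclobutane closures used for copaene-type sesquiterpenes and intramolecular Claisen acyl transfers.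

Step 11
Reactants: 15 (1R,2R,6S,7S,8R)-6-(hydroxymethyl)-11,11-dimethoxy-2,6,9-trimethyltricyclo[5.4.0.0(2,8)]undec-9-ene-3,5-dione
Product: 17 (1R,2R,3R,5R,6S,7S,8R)-3,5-dihydroxy-6-(hydroxymethyl)-2,6,9-trimethyltricyclo[5.4.0.0(2,8)]undec-9-en-11-one, via ketal triol 16 (not isolated)
Conditions: Me4NBH(OAc)3, MeCN–AcOH 1:1, −20 °C to rt; then 1 M HCl, THF, rt
Reagents that add atoms: water, O
Why: Evans–Saksena directed reduction, in which the hydroxymethyl group delivers hydride to the neighbouring ketone from its own face and the new carbinol then delivers hydride to the second ketone (anti-1,3-diol), sets both carbinol centres, and acid then hydrolyses the ketal to the conjugated enone.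

Step 12
Reactants: 17 (1R,2R,3R,5R,6S,7S,8R)-3,5-dihydroxy-6-(hydroxymethyl)-2,6,9-trimethyltricyclo[5.4.0.0(2,8)]undec-9-en-11-one; 18 (2Z)-2-methylbut-2-enoic anhydride
Product: 19 [(1R,2R,3R,5R,6S,7S,8R)-2,6,9-trimethyl-3,5-bis{[(2Z)-2-methylbut-2-enoyl]oxy}-11-oxotricyclo[5.4.0.0(2,8)]undec-9-en-6-yl]methyl (2Z)-2-methylbut-2-enoate (CNP0266467.1)
Conditions: LiN(SiMe3)2 (3.3 equiv), THF, −78 °C; then 18 (4.5 equiv), −78 to 0 °C; aq NH4Cl
Reagents that add atoms: (2Z)-2-methylbut-2-enoic anhydride (further equivalents of 18), C/C=C(/C)C(=O)OC(=O)/C(C)=C\C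
Why: Acylation of the three lithium alkoxides, each of which takes one angeloyl group from its own molecule of anhydride and releases one lithium angelate (three molecules of 18 consumed, used in excess), esterifies the hindered hydroxyls without a nucleophilic catalyst, which avoids Z-to-E isomerization to tiglates; the bridgehead α-carbon of the enone cannot enolize.

## Compound list

1 | 4-methoxy-2-methylphenol | COc1ccc(O)c(C)c1 | starting material
2 | methyl (2E)-4-bromo-2-methylbut-2-enoate | COC(=O)/C(C)=C/CBr | starting material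
3 | methyl (2E)-4-(4-methoxy-2-methylphenoxy)-2-methylbut-2-enoate | COC(=O)/C(C)=C/COc1ccc(OC)cc1C | intermediate
4 | methyl 2-(2-hydroxy-5-methoxy-3-methylphenyl)-2-methylbut-3-enoate (racemic, not isolated) | COC(=O)C(C)(C=C)c1cc(OC)cc(C)c1O | intermediate
5 | rac-3-ethenyl-5-methoxy-3,7-dimethyl-1-benzofuran-2(3H)-one | COc1cc(C)c2OC(=O)C(C)(C=C)c2c1 | intermediate
6 | rac-2-(1-hydroxy-2-methylbut-3-en-2-yl)-4-methoxy-6-methylphenol | OCC(C)(C=C)c1cc(OC)cc(C)c1O | intermediate
7 | ethenyl propanoate (vinyl propionate) | CCC(=O)OC=C | starting material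
8 | (2S)-2-(2-hydroxy-5-methoxy-3-methylphenyl)-2-methylbut-3-en-1-yl propanoate | CCC(=O)OC[C@@](C)(C=C)c1cc(OC)cc(C)c1O | intermediate
9 | (2S)-2-(3,3-dimethoxy-5-methyl-6-oxocyclohexa-1,4-dien-1-yl)-2-methylbut-3-en-1-yl propanoate | CCC(=O)OC[C@@](C)(C=C)C1=CC(OC)(OC)C=C(C)C1=O | intermediate
10 | (1S,5aR,9aS)-1-ethenyl-6,6-dimethoxy-1,5,8-trimethyl-1,2,5,5a,6,9a-hexahydro-3-benzoxepine-4,9-dione (cis-fused; both epimers at C5) | C=C[C@]1(C)COC(=O)C(C)[C@H]2[C@@H]1C(=O)C(C)=CC2(OC)OC | intermediate
11 | (1S,5aR,9R,9aS)-1-ethenyl-9-hydroxy-6,6-dimethoxy-1,5,8-trimethyl-1,5,5a,6,9,9a-hexahydro-3-benzoxepin-4(2H)-one | C=C[C@]1(C)COC(=O)C(C)[C@H]2[C@@H]1[C@@H](O)C(C)=CC2(OC)OC | intermediate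
12 | (1S,5aR,9R,9aS)-1-acetyl-9-hydroxy-6,6-dimethoxy-1,5,8-trimethyl-1,5,5a,6,9,9a-hexahydro-3-benzoxepin-4(2H)-one | CC(=O)[C@]1(C)COC(=O)C(C)[C@H]2[C@@H]1[C@@H](O)C(C)=CC2(OC)OC | intermediate
13 | (1S,5aS,9S,9aS)-1-acetyl-9-bromo-6,6-dimethoxy-1,5,8-trimethyl-1,5,5a,6,9,9a-hexahydro-3-benzoxepin-4(2H)-one | CC(=O)[C@]1(C)COC(=O)C(C)[C@H]2[C@@H]1[C@H](Br)C(C)=CC2(OC)OC | intermediate
14 | tricyclic keto-lactone: 13 after bonding of the lactone α-carbon to the former C–Br carbon (cyclobutane closed, lactone intact; stereocentres as in 15; not isolated) | CC(=O)[C@]1(C)COC(=O)[C@@]2(C)[C@H]3[C@@H]1[C@@H]2C(C)=CC3(OC)OC | intermediate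
15 | (1R,2R,6S,7S,8R)-6-(hydroxymethyl)-11,11-dimethoxy-2,6,9-trimethyltricyclo[5.4.0.0(2,8)]undec-9-ene-3,5-dione | OC[C@]1(C)[C@@H]2[C@H]3C(OC)(OC)C=C(C)[C@@H]2[C@@]3(C)C(=O)CC1=O | intermediate
16 | (1R,2R,3R,5R,6S,7S,8R)-6-(hydroxymethyl)-11,11-dimethoxy-2,6,9-trimethyltricyclo[5.4.0.0(2,8)]undec-9-ene-3,5-diol (not isolated) | OC[C@]1(C)[C@@H]2[C@H]3C(OC)(OC)C=C(C)[C@@H]2[C@@]3(C)[C@H](O)C[C@H]1O | intermediate
17 | (1R,2R,3R,5R,6S,7S,8R)-3,5-dihydroxy-6-(hydroxymethyl)-2,6,9-trimethyltricyclo[5.4.0.0(2,8)]undec-9-en-11-one | OC[C@]1(C)[C@@H]2[C@H]3C(=O)C=C(C)[C@@H]2[C@@]3(C)[C@H](O)C[C@H]1O | intermediate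
18 | (2Z)-2-methylbut-2-enoic anhydride (angelic anhydride) | C/C=C(/C)C(=O)OC(=O)/C(C)=C\C | starting material
19 | CNP0266467.1, the tris-angelate of 17 | C/C=C(/C)C(=O)OC[C@]1(C)[C@@H]2[C@H]3C(=O)C=C(C)[C@@H]2[C@@]3(C)[C@H](OC(=O)/C(C)=C\C)C[C@H]1OC(=O)/C(C)=C\C | target

## Step count and risks

Total steps: 12. Longest linear sequence: 12 (from 1).

**Step 10 (enolate cascade).** It can fail through O-alkylation of the ketone enolate by the allylic bromide, or through a sluggish acyl transfer onto the hindered lactone. The fallback sets out from 11 and comes back at 15, with the two rings closed separately and the ketone made only after the bromide is gone. Appel bromination of 11 (PPh3, CBr4) gives (1S,5aS,9S,9aS)-9-bromo-1-ethenyl-6,6-dimethoxy-1,5,8-trimethyl-1,5,5a,6,9,9a-hexahydro-3-benzoxepin-4(2H)-one F7. One equivalent of LiN(iPr)2 then closes the cyclobutane to the vinyl-substituted tricyclic lactone F8. Wacker oxidation as in step 8 gives 14, this time isolated, and NaOMe in MeOH opens the lactone to the methyl ester and effects the Dieckmann-type Claisen closure to 15.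

**Step 6 (intramolecular Michael addition).** It can fail through poor face selectivity relative to the quaternary centre, or through 1,2-addition and base damage to the dienone. The fallback sets out from 8 and comes back at 10, with the enolate generated reductively under chelation instead of by an amide base. Methanolysis of 8 (K2CO3, MeOH) gives 2-[(2S)-1-hydroxy-2-methylbut-3-en-2-yl]-4-methoxy-6-methylphenol F4. PhI(OAc)2 in MeOH gives 6-[(2S)-1-hydroxy-2-methylbut-3-en-2-yl]-4,4-dimethoxy-2-methylcyclohexa-2,5-dien-1-one F5. Acylation with 2-bromopropanoyl bromide and pyridine gives (2S)-2-(3,3-dimethoxy-5-methyl-6-oxocyclohexa-1,4-dien-1-yl)-2-methylbut-3-en-1-yl 2-bromopropanoate F6. SmI2 in THF at −78 °C forms the samarium enolate regiospecifically, and its Reformatsky-type conjugate addition gives 10.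

**Step 4 (lipase resolution).** The yield is capped at 50%, and the selectivity for a primary alcohol next to a quaternary centre is uncertain. The fallback sets out from 5 and comes back at 8, replacing the resolution by a desymmetrization. Ozonolysis of the vinyl group of 5 with LiAlH4 work-up gives the prochiral 2-(2-hydroxy-5-methoxy-3-methylphenyl)-2-methylpropane-1,3-diol F1. Lipase-catalysed monoacylation of one enantiotopic CH2OH with ethenyl propanoate gives (2R)-3-hydroxy-2-(2-hydroxy-5-methoxy-3-methylphenyl)-2-methylpropyl propanoate F2. Swern oxidation gives (2S)-2-(2-hydroxy-5-methoxy-3-methylphenyl)-2-methyl-3-oxopropyl propanoate F3, and Wittig methylenation with Ph3P=CH2 restores the vinyl group and gives 8.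

## Further compounds

F1 | step 4 | 2-(2-hydroxy-5-methoxy-3-methylphenyl)-2-methylpropane-1,3-diol | OCC(C)(CO)c1cc(OC)cc(C)c1O
F2 | step 4 | (2R)-3-hydroxy-2-(2-hydroxy-5-methoxy-3-methylphenyl)-2-methylpropyl propanoate | CCC(=O)OC[C@@](C)(CO)c1cc(OC)cc(C)c1O
F3 | step 4 | (2S)-2-(2-hydroxy-5-methoxy-3-methylphenyl)-2-methyl-3-oxopropyl propanoate | CCC(=O)OC[C@@](C)(C=O)c1cc(OC)cc(C)c1O
F4 | step 6 | 2-[(2S)-1-hydroxy-2-methylbut-3-en-2-yl]-4-methoxy-6-methylphenol | OC[C@@](C)(C=C)c1cc(OC)cc(C)c1O
F5 | step 6 | 6-[(2S)-1-hydroxy-2-methylbut-3-en-2-yl]-4,4-dimethoxy-2-methylcyclohexa-2,5-dien-1-one | OC[C@@](C)(C=C)C1=CC(OC)(OC)C=C(C)C1=O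
F6 | step 6 | (2S)-2-(3,3-dimethoxy-5-methyl-6-oxocyclohexa-1,4-dien-1-yl)-2-methylbut-3-en-1-yl 2-bromopropanoate (both epimers at the C–Br carbon) | CC(Br)C(=O)OC[C@@](C)(C=C)C1=CC(OC)(OC)C=C(C)C1=O
F7 | step 10 | (1S,5aS,9S,9aS)-9-bromo-1-ethenyl-6,6-dimethoxy-1,5,8-trimethyl-1,5,5a,6,9,9a-hexahydro-3-benzoxepin-4(2H)-one | C=C[C@]1(C)COC(=O)C(C)[C@H]2[C@@H]1[C@H](Br)C(C)=CC2(OC)OC
F8 | step 10 | vinyl-substituted tricyclic lactone (14 with ethenyl in place of acetyl) | C=C[C@]1(C)COC(=O)[C@@]2(C)[C@H]3[C@@H]1[C@@H]2C(C)=CC3(OC)OC
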